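I decide to rank these flasks by counting turnovers of the step that makes Ze.

    Ju ⇌ Ze (K1 = 0.684, k1 = 0.0949 s⁻¹, Ea1 = 77.0 kJ mol⁻¹, ΔH1 = −5.00 kJ mol⁻¹)
    Ju ⇌ Xa (K2 = 2.21, k2 = 0.0537 s⁻¹, Ea2 = 85.0 kJ mol⁻¹, ΔH2 = −41.0 kJ mol⁻¹)
    Ju ⇌ Wa (K3 = 18.3, k3 = 7.74 × 10⁻⁴ s⁻¹, Ea3 = 95.0 kJ mol⁻¹, ΔH3 = −27.0 kJ mol⁻¹)
    Ju ⇌ Ul (K4 = 5.84, k4 = 0.0240 s⁻¹, Ea4 = 79.0 kJ mol⁻¹, ΔH4 = −54.0 kJ mol⁻¹)
    Ju + Ej → Ju.Ej (k5 = 1.26 M⁻¹ s⁻¹, Ea5 = 61.0 kJ mol⁻¹)
    (constants at 25 °C)

common to all: Ju 2.0 M; Ej 0.0400 M; time 4.0 min

| flask | remark | temperature |
|---|---|---|
| blue | at −35 °C until 3.0 min, from then on at 25 °C |  |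
| teal |  | −5 °C |
| green |  | 25 °C |
| violet |  | −35 °C |

- the flask that comes out highest in amount of Ze, in percent of the Ju charged, or "all alike" when all lie within 1.5 percentage points (blue / teal / green / violet / all alike)
- Ze at the end, in percent of the Ju charged, blue
- Ze at the end, in percent of the Ju charged, teal
- Ze at the end, in percent of the Ju charged, green
- Ze at the end, in percent of the Ju charged, violet

- all constants are for 25 °C and move with temperature by the activation energies and enthalpies

In teal, at −5 °C, the Arrhenius law lowers the constant of the step to Ze to 0.00294 s⁻¹, so over 4.0 min the step makes 0.705 turnovers. That number, the forward rate constant at the temperature of the flask multiplied by the time spent there and summed over the stretches of the run, is the turnover count; it is elapsed time measured in time constants of the step. Violet reaches 0.00910 and green 22.8. Blue makes 0.00682 in its cold stretch and 5.69 after the change, together 5.70.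

Now I build teal up by hand. With the step to Ze on its own, the equilibrium constant at this temperature is 0.857, the back constant is 0.00343 s⁻¹, and the system has one pole, which puts Ze at 36.1% of the Ju charged at the end.

Next I add a one-way drain out of Ju into Xa, Ul and Wa, of 0.00185 s⁻¹ in sum. The system now has two poles, with time constants 2.27 min and 19.3 min. Ze rises on the fast one and decays on the slow one, and the figure drops to 29.1%.

Last comes Ej. With [Ju] far above [Ej], its step is pseudo-first-order in Ej, with a time constant of 6.23 s, much shorter than that of the step to Ze. In teal Ej is the limiting reagent of that step, and by my reckoning it takes 2.00% of the Ju early on. That scales teal to 28.5%, the number I commit to.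

Violet's count lies far below one, so I take its Ze as 0.905%. In green the steps to Xa and Ul also make 12.9 and 5.76 turnovers, while the step to Wa makes 0.186. I therefore share the Ju in green by the equilibrium constants with Wa set aside, and after the cut for Ej this gives 6.89%. Teal comes out above both. In blue, after the change, the step to Ul makes 1.44 turnovers, fewer than in green, so I expect blue above green's figure, and with blue's count for the step to Ze well past one I expect it nearer green than teal.

The forecast also names teal, with 11.5% for blue, 28.5% for teal, 7.3% for green and 0.9% for violet. Its ground for teal is that Ze, at that temperature, “builds up well ahead of the other channels”. Its green stands a little above mine, and it gives blue a number where I gave a direction.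

The simulation gives Ze at 11.2% in blue, 28.5% in teal, 7.34% in green and 0.892% in violet, so teal stands highest. In blue, up to 3.0 min, the step to Ze made 0.00682 turnovers, and at that moment Ej stood at 40.2% of its own charge, Ju at 97.8% and Ze at 0.672%. After the change to 25 °C, blue's count rose by 5.69, more than teal's 0.705 over its whole run; Ej went to 0%, Ju fell to 15.5%, Xa reached 37.5%, and Ze ended at 11.2%.

The constants were chosen freely; the rest is arithmetic.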